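**Retrosynthetic overview**

1. Feature: ring A has para-disposed oxygens at C5 (free OH, peri to the C4 carbonyl) and C8 (OMe), with C6–H and C7–OMe between them. C5–C6–C7–C8 therefore match the four carbons of methyl semisquarate one for one, and C4a=C8a is the C5=C6 bond of a 2-aryl-4H-pyran-4-one (ring C carrying ring B).
2. Disconnection of C5–C4a: ring A goes back to a 3,4-dimethoxy-4-(4-oxopyran-2-yl)cyclobutenone, which should ring-expand on heating (4π opening, 6π closure, enolization).
3. Disconnection of C8–C8a: the cyclobutenone comes from 1,2-addition of the C6-lithiated 2-arylpyranone to methyl semisquarate, followed by O-methylation of the carbinol.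
4. The pyranone comes from C-acylation of the enolate of (E)-4-methoxybut-3-en-2-one with the benzyl-protected aroyl chloride and acid-induced ring closure.
5. Ring order: ring B is bought, ring C is closed first, the four-membered ring is attached next, ring A is formed last; benzyl hydrogenolysis ends the route.

Key step: step 9

Remark: the target has no stereocentre; every intermediate that carries one is made and used as a racemate, and that centre is destroyed again later in the route.

**Route**

Step 1
Reactants: 1 3-hydroxy-4,5-dimethoxybenzoic acid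
Product: 2 benzyl 3-(benzyloxy)-4,5-dimethoxybenzoate
Conditions: BnBr (2.5 equiv), K2CO3, DMF, 60 °C
Reagents that add atoms: benzyl bromide, BrCc1ccccc1
Why: Williamson O-alkylation of both the phenoxide and the carboxylate masks the future 3'-OH as a benzyl ether for the base and organometallic steps ahead.

Step 2
Reactants: 2 benzyl 3-(benzyloxy)-4,5-dimethoxybenzoate
Product: 3 3-(benzyloxy)-4,5-dimethoxybenzoic acid
Conditions: NaOH, THF/MeOH/H2O, 60 °C; then 1 M HCl
Reagents that add atoms: sodium hydroxide, [Na+].[OH-]
Why: saponification cleaves only the benzyl ester, since the aryl benzyl ether is inert to hydroxide.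

Step 3
Reactants: 3 3-(benzyloxy)-4,5-dimethoxybenzoic acid
Product: 4 3-(benzyloxy)-4,5-dimethoxybenzoyl chloride
Conditions: (COCl)2, DMF (cat.), CH2Cl2, 0 °C to rt
Reagents that add atoms: oxalyl chloride, O=C(Cl)C(=O)Cl
Why: acid chloride formation through the catalytic chloroiminium species is mild enough to leave all three ethers untouched.

Step 4
Reactants: 4 3-(benzyloxy)-4,5-dimethoxybenzoyl chloride; 5 (E)-4-methoxybut-3-en-2-one
Product: 7 (E)-1-[3-(benzyloxy)-4,5-dimethoxyphenyl]-5-methoxypent-4-ene-1,3-dione, via lithium dienolate 6 (not isolated)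
Conditions: 5 (2 equiv), LiN(SiMe3)2 (2 equiv), THF, −78 °C; then 4 (1 equiv), −78 °C; 1 M HCl quench
Reagents that add atoms: none
Why: Claisen-type C-acylation of the kinetic lithium enolate formed at the methyl group of the vinylogous ester should give the 1,3-diketone, the second equivalent of enolate taking up its acidic proton so that acylation stops after one aroyl group.

Step 5
Reactants: 7 (E)-1-[3-(benzyloxy)-4,5-dimethoxyphenyl]-5-methoxypent-4-ene-1,3-dione
Product: 8 2-[3-(benzyloxy)-4,5-dimethoxyphenyl]-4H-pyran-4-one
Conditions: CF3CO2H, toluene, rt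
Reagents that add atoms: none
Why: acid-catalysed 6-endo oxa-Michael addition of the aryl-ketone enol oxygen to the β-methoxyenone, then β-elimination of methanol, should close ring C as the 4-pyranone (γ-pyrone synthesis from β-methoxyenone diketones).

Step 6
Reactants: 9 dimethyl squarate (3,4-dimethoxycyclobut-3-ene-1,2-dione)
Product: 11 methyl semisquarate (3-methoxycyclobut-3-ene-1,2-dione), via hydroxycyclobutenone 10 (not isolated)
Conditions: LiAlH(OtBu)3, THF, −78 °C; H2O quench; then conc. HCl (cat.), CH2Cl2, rt
Reagents that add atoms: none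
Why: the bulky alkoxyaluminium hydride adds 1,2 to one squarate carbonyl and stops there (racemic carbinol 10), and acid then ionizes the carbinol with allylic transposition and net loss of methanol, which is the standard squarate-to-cyclobutenedione conversion.

Step 7
Reactants: 8 2-[3-(benzyloxy)-4,5-dimethoxyphenyl]-4H-pyran-4-one; 11 methyl semisquarate
Product: 13 4-{6-[3-(benzyloxy)-4,5-dimethoxyphenyl]-4-oxo-4H-pyran-2-yl}-4-hydroxy-3-methoxycyclobut-2-en-1-one (racemic), via 6-lithiopyranone 12 (not isolated)
Conditions: lithium 2,2,6,6-tetramethylpiperidide (from the amine and n-BuLi, 1.1 equiv), THF, −78 °C, 15 min; then 11 (1.2 equiv), −78 °C; AcOH quench at −78 °C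
Reagents that add atoms: none
Why: Proposed new method: the pyranone C6–H, next to the ring oxygen and vinylogous to the C4 carbonyl, should be the kinetically most acidic site toward the hindered non-nucleophilic amide (closest known reaction type: C2 lithiation of chromones with lithium amides at −78 °C), and the resulting α-oxygenated vinyllithium should add 1,2 to the more ketone-like carbonyl of 11, the one next to C–OMe rather than the less electrophilic vinylogous ester carbonyl, as aryl- and alkenyllithiums do with squarates and semisquarates, giving the carbinol stereocentre as a racemate.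

Step 8
Reactants: 13 4-{6-[3-(benzyloxy)-4,5-dimethoxyphenyl]-4-oxo-4H-pyran-2-yl}-4-hydroxy-3-methoxycyclobut-2-en-1-one
Product: 14 4-{6-[3-(benzyloxy)-4,5-dimethoxyphenyl]-4-oxo-4H-pyran-2-yl}-3,4-dimethoxycyclobut-2-en-1-one (racemic)
Conditions: MeI, Ag2O, 4 Å molecular sieves, MeCN, rt, dark
Reagents that add atoms: iodomethane, CI
Why: Purdie-type O-methylation with Ag2O works under nearly neutral conditions, so the base-sensitive 4-hydroxycyclobutenone should be etherified without ring opening and with its (racemic) stereocentre untouched.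

Step 9
Reactants: 14 4-{6-[3-(benzyloxy)-4,5-dimethoxyphenyl]-4-oxo-4H-pyran-2-yl}-3,4-dimethoxycyclobut-2-en-1-one
Product: 17 3'-(benzyloxy)-5-hydroxy-7,8,4',5'-tetramethoxyflavone, via dienylketene 15 (not isolated), via cyclohexadienone 16 (not isolated)
Conditions: degassed toluene (0.01 M), 110 °C, Ar
Reagents that add atoms: none
Why: Proposed new method: heat should open the C1–C4 bond of cyclobutenone 14 by conrotatory 4π electrocyclic ring opening, the C4 methoxy donor rotating outward so that the pyranonyl group lies cis to the ketene in dienylketene 15 (O=C=CH–C(OMe)=C(OMe)–C6=C5), which then closes by thermal disrotatory 6π electrocyclization between the ketene carbon and pyranone C5 to dione 16, whose new sp3 C–H between two carbonyls enolizes to the C5 phenol hydrogen-bonded to C4=O. The closest known reaction type is the Moore–Liebeskind ring expansion of 4-aryl-, 4-heteroaryl- and 4-alkenyl-4-alkoxycyclobutenones to mono-protected hydroquinones, whereas a 4-oxo-4H-pyran-2-yl group, whose C5=C6 bond belongs to a vinylogous ester, has not served as the unsaturated 4-substituent. Ring A is the only ring closed, by the 6π electrocyclization that forms the C5–C4a bond (flavone numbering) on the preformed ring C, and the gain of aromaticity drives the final tautomerization. No lasting stereocentre is created: the racemic quaternary carbon of 14 becomes aromatic C8 and the sp3 C4a of 16 is planarized on enolization. The step needs outward torquoselectivity for the 4-methoxy group, which the general preference of oxygen donors on the sp3 carbon of cyclobutenones for outward rotation should secure, and closure at pyranone C5, the only carbon neighbour of C6 in the ring; because the tertiary oxygen was methylated in step 8, C8 emerges as OMe and C5 as free OH without any hydroquinone differentiation.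

Step 10
Reactants: 17 3'-(benzyloxy)-5-hydroxy-7,8,4',5'-tetramethoxyflavone
Product: 18 5,3'-dihydroxy-7,8,4',5'-tetramethoxyflavone
Conditions: H2 (1 atm), Pd/C (10 wt% Pd on carbon), EtOAc/MeOH, rt
Reagents that add atoms: none
Why: hydrogenolysis of the benzylic C–O bond should free the 3'-phenol while the chromone C2=C3 bond and the aryl methyl ethers stay intact under these mild conditions.

**Compound list**

1 | 3-hydroxy-4,5-dimethoxybenzoic acid | COc1cc(C(=O)O)cc(O)c1OC | starting material
2 | benzyl 3-(benzyloxy)-4,5-dimethoxybenzoate | COc1cc(C(=O)OCc2ccccc2)cc(OCc2ccccc2)c1OC | intermediate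
3 | 3-(benzyloxy)-4,5-dimethoxybenzoic acid | COc1cc(C(=O)O)cc(OCc2ccccc2)c1OC | intermediate
4 | 3-(benzyloxy)-4,5-dimethoxybenzoyl chloride | COc1cc(C(=O)Cl)cc(OCc2ccccc2)c1OC | intermediate
5 | (E)-4-methoxybut-3-en-2-one | CO/C=C/C(C)=O | starting material
6 | lithium (E)-4-methoxybuta-1,3-dien-2-olate (formed in the flask) | [Li+].[O-]C(=C)/C=C/OC | intermediate
7 | (E)-1-[3-(benzyloxy)-4,5-dimethoxyphenyl]-5-methoxypent-4-ene-1,3-dione | COc1cc(C(=O)CC(=O)/C=C/OC)cc(OCc2ccccc2)c1OC | intermediate
8 | 2-[3-(benzyloxy)-4,5-dimethoxyphenyl]-4H-pyran-4-one | COc1cc(-c2cc(=O)cco2)cc(OCc2ccccc2)c1OC | intermediate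
9 | dimethyl squarate (3,4-dimethoxycyclobut-3-ene-1,2-dione) | COC1=C(OC)C(=O)C1=O | starting material
10 | 4-hydroxy-2,3-dimethoxycyclobut-2-en-1-one (racemic, formed in the flask) | COC1=C(OC)C(O)C1=O | intermediate
11 | methyl semisquarate (3-methoxycyclobut-3-ene-1,2-dione) | COC1=CC(=O)C1=O | intermediate
12 | {6-[3-(benzyloxy)-4,5-dimethoxyphenyl]-4-oxo-4H-pyran-2-yl}lithium (formed in the flask) | [Li]c1cc(=O)cc(-c2cc(OC)c(OC)c(OCc3ccccc3)c2)o1 | intermediate
13 | 4-{6-[3-(benzyloxy)-4,5-dimethoxyphenyl]-4-oxo-4H-pyran-2-yl}-4-hydroxy-3-methoxycyclobut-2-en-1-one (racemic) | COC1=CC(=O)C1(O)c1cc(=O)cc(-c2cc(OC)c(OC)c(OCc3ccccc3)c2)o1 | intermediate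
14 | 4-{6-[3-(benzyloxy)-4,5-dimethoxyphenyl]-4-oxo-4H-pyran-2-yl}-3,4-dimethoxycyclobut-2-en-1-one (racemic) | COC1=CC(=O)C1(OC)c1cc(=O)cc(-c2cc(OC)c(OC)c(OCc3ccccc3)c2)o1 | intermediate
15 | (3Z)-4-{6-[3-(benzyloxy)-4,5-dimethoxyphenyl]-4-oxo-4H-pyran-2-yl}-3,4-dimethoxybuta-1,3-dien-1-one (dienylketene, formed in the flask) | O=C=C/C(OC)=C(OC)\c1cc(=O)cc(-c2cc(OC)c(OC)c(OCc3ccccc3)c2)o1 | intermediate
16 | 2-[3-(benzyloxy)-4,5-dimethoxyphenyl]-7,8-dimethoxy-4aH-chromene-4,5-dione (racemic, formed in the flask) | COC1=CC(=O)C2C(=O)C=C(c3cc(OC)c(OC)c(OCc4ccccc4)c3)OC2=C1OC | intermediate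
17 | 3'-(benzyloxy)-5-hydroxy-7,8,4',5'-tetramethoxyflavone | COc1cc(-c2cc(=O)c3c(O)cc(OC)c(OC)c3o2)cc(OCc2ccccc2)c1OC | intermediate
18 | 5,3'-dihydroxy-7,8,4',5'-tetramethoxyflavone | COc1cc(-c2cc(=O)c3c(O)cc(OC)c(OC)c3o2)cc(O)c1OC | target

**Step count**

Total steps: 10. Longest linear sequence: 9 steps (1 → 2 → 3 → 4 → 7 → 8 → 13 → 14 → 17 → 18, steps 1–5 and 7–10); the squarate branch (step 6) joins at step 7.

**Steps most likely to fail**

1. Step 7 (proposed new method). Deprotonation may occur at C3 or C5 next to the carbonyl instead of C6, the lithiated pyranone may add to unreacted pyranone or fragment before it meets the dione, or it may attack the wrong carbonyl of the semisquarate. The fallback gives up the pyranone-first order and uses known chemistry. It sets out from acid chloride 4 and the bought 2'-hydroxy-3',4',6'-trimethoxyacetophenone (CC(=O)c1c(O)c(OC)c(OC)cc1OC). O-Acylation in pyridine with catalytic DMAP should give 2-acetyl-3,5,6-trimethoxyphenyl 3-(benzyloxy)-4,5-dimethoxybenzoate F1. Baker–Venkataraman acyl shift (KOH, pyridine, 50 °C) should give 1-[3-(benzyloxy)-4,5-dimethoxyphenyl]-3-(2-hydroxy-3,4,6-trimethoxyphenyl)propane-1,3-dione F2. Cyclodehydration (TsOH, toluene, reflux) should give 3'-(benzyloxy)-5,7,8,4',5'-pentamethoxyflavone F3. BCl3 with pentamethylbenzene in CH2Cl2 (−78 to 0 °C) should then remove the benzyl group and, by chelation to the C4 carbonyl, the peri 5-O-methyl group only, which returns to the route at 18.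

2. Step 9 (proposed new method). The 6π closure onto the electron-poor vinylogous-ester C5=C6 bond may be too slow, so that the ketene dimerizes or is captured by adventitious nucleophiles, or part of the material may open with inward rotation and end as lactone by-products. The fallback again uses known chemistry and sets out from acid chloride 4. Partial reduction (LiAlH(OtBu)3, THF, −78 °C) should give 3-(benzyloxy)-4,5-dimethoxybenzaldehyde F4. Claisen–Schmidt condensation with the same bought acetophenone (KOH, EtOH, rt) should give (E)-3-[3-(benzyloxy)-4,5-dimethoxyphenyl]-1-(2-hydroxy-3,4,6-trimethoxyphenyl)prop-2-en-1-one F5. Oxidative cyclization (I2 cat., DMSO, 130 °C) should lead to the same pentamethoxyflavone F3 as above, and the same BCl3 treatment returns to the route at 18.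

3. Step 8. Alkylation of the hindered tertiary hydroxyl may be incomplete, and the basic silver oxide surface may open the strained ring (retro-aldol-type cleavage or rearrangement to a butenolide) before methylation. The fallback drops the protection and sets out from 13. Heating 13 in degassed toluene under argon should run the same ring expansion with the free hydroxyl and give 3'-(benzyloxy)-5,8-dihydroxy-7,4',5'-trimethoxyflavone F6. Methylation of F6 with MeI (1.05 equiv) and K2CO3 in acetone at rt under argon should alkylate only the C8 hydroxyl, because the C5 hydroxyl is locked in a hydrogen bond to C4=O, and this returns to the route at 17.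

**Further compounds**

F1 | step 7 | 2-acetyl-3,5,6-trimethoxyphenyl 3-(benzyloxy)-4,5-dimethoxybenzoate | CC(=O)c1c(OC(=O)c2cc(OC)c(OC)c(OCc3ccccc3)c2)c(OC)c(OC)cc1OC
F2 | step 7 | 1-[3-(benzyloxy)-4,5-dimethoxyphenyl]-3-(2-hydroxy-3,4,6-trimethoxyphenyl)propane-1,3-dione | COc1cc(C(=O)CC(=O)c2c(O)c(OC)c(OC)cc2OC)cc(OCc2ccccc2)c1OC
F3 | step 7 | 3'-(benzyloxy)-5,7,8,4',5'-pentamethoxyflavone | COc1cc(-c2cc(=O)c3c(OC)cc(OC)c(OC)c3o2)cc(OCc2ccccc2)c1OC
F4 | step 9 | 3-(benzyloxy)-4,5-dimethoxybenzaldehyde | COc1cc(C=O)cc(OCc2ccccc2)c1OC
F5 | step 9 | (E)-3-[3-(benzyloxy)-4,5-dimethoxyphenyl]-1-(2-hydroxy-3,4,6-trimethoxyphenyl)prop-2-en-1-one | COc1cc(/C=C/C(=O)c2c(O)c(OC)c(OC)cc2OC)cc(OCc2ccccc2)c1OC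
F6 | step 8 | 3'-(benzyloxy)-5,8-dihydroxy-7,4',5'-trimethoxyflavone | COc1cc(-c2cc(=O)c3c(O)cc(OC)c(O)c3o2)cc(OCc2ccccc2)c1OC
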